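**Retrosynthetic overview**
1. The target 9 is 3-bromohomofascaplysin C, a flat 12H-pyrido[1,2-a:3,4-b']diindole with CHO at C13 and Br at C3.
2. Last disconnection: the central pyridine ring (N5–C6 and C7–C7a) opens to 3-formyl-2,2'-biindole 6 plus vinylene carbonate 7, closed by a new Rh(III) N–H/C–H [4+2] annulation.
3. 6 comes from N-Boc biindole 5, made by site-selective Suzuki coupling (C12a–C12b bond) of 2,6-dibromoindole-3-carbaldehyde 3 with N-Boc-indol-2-ylboronic acid 4.
4. 3 comes from 6-bromooxindole 1 by Vilsmeier–Haack–Arnold bromoformylation, which installs CHO and the C2–Br handle together; the C6–Br is bought.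
5. Ring order: both indole units are purchased; the only ring built is the central pyridine ring, closed in the last step.

Assumption: the target has no stereocentre or stereogenic axis, so "single enantiomer" does not apply and the achiral compound drawn is made.

**Route**

Step 1
Reactants: 1 6-bromoindolin-2-one (6-bromooxindole)
Product: 3 2,6-dibromo-1H-indole-3-carbaldehyde, via iminium bromide 2 (not isolated)
Conditions: POBr3 (2.5 equiv), DMF (3 equiv), CHCl3, 0 °C then reflux; then ice–H2O
Reagents that add atoms: N,N-dimethylformamide CN(C)C=O; phosphorus oxybromide O=P(Br)(Br)Br; water O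
Why: Vilsmeier–Haack–Arnold haloformylation: the bromo-Vilsmeier reagent formylates the oxindole enol at C3 and converts the lactam C=O into the C2–Br, so the ring aromatises to the 2-bromoindole iminium 2, which water hydrolyses to the aldehyde while the aryl C6–Br is inert.

Step 2
Reactants: 3 2,6-dibromo-1H-indole-3-carbaldehyde; 4 [1-(tert-butoxycarbonyl)-1H-indol-2-yl]boronic acid (1.15 equiv)
Product: 5 tert-butyl 6'-bromo-3'-formyl-1'H-[2,2'-biindole]-1-carboxylate
Conditions: Pd(PPh3)4 (5 mol%), K2CO3 (3 equiv), DME/H2O 4:1, 75 °C
Reagents that add atoms: none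
Why: Site-selective Suzuki–Miyaura coupling: oxidative addition is much faster at the C2–Br, a vinylogous acyl (imidoyl-type) bromide activated by N1 and the 3-formyl group, than at the unactivated C6–Br, and the N-Boc group keeps the 2-indolylboronic acid from protodeboronating.

Step 3
Reactants: 5 tert-butyl 6'-bromo-3'-formyl-1'H-[2,2'-biindole]-1-carboxylate
Product: 6 6-bromo-1H,1'H-[2,2'-biindole]-3-carbaldehyde
Conditions: CF3CH2OH, 150 °C (microwave), 1 h
Reagents that add atoms: none
Why: Thermolytic N-Boc cleavage in a fluorinated alcohol: the carbamate on the weakly basic indole nitrogen fragments to isobutene and CO2 under neutral conditions, leaving the aldehyde, both N–H groups and the aryl bromide untouched.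

Step 4
Reactants: 6 6-bromo-1H,1'H-[2,2'-biindole]-3-carbaldehyde; 7 vinylene carbonate (1,3-dioxol-2-one, 2 equiv)
Product: 9 3-bromo-12H-pyrido[1,2-a:3,4-b']diindole-13-carbaldehyde (target), via arylacetaldehyde 8 (not isolated)
Conditions: [Cp*RhCl2]2 (4 mol%), AgSbF6 (16 mol%), NaOAc (30 mol%), PivOH (1 equiv), ClCH2CH2Cl, 100 °C
Reagents that add atoms: none
Why: Proposed new method: a Cp*Rh(III)-catalysed, redox-neutral N–H/C–H [4+2] annulation of a 3-formyl-2,2'-biindole with vinylene carbonate as an acetylene equivalent; acetate-assisted metalation of the more acidic N1–H (vinylogous formamide) and concerted metalation–deprotonation at C3' of the other indole give a five-membered rhodacycle, helped by the N1'–H···O=CH hydrogen bond that holds the biindole syn-planar; insertion of vinylene carbonate and β-oxygen elimination/decarboxylation unmask the C3'–CH2CHO group of 8, and condensation of N1–H with that aldehyde followed by dehydration closes the aromatic pyridine ring; the formyl group blocks C3, so neither the opposite N1'–H/C3–H annulation nor a Friedel–Crafts closure to an indolocarbazole is possible; the closest known reaction type is the Rh(III)-catalysed annulation of 2-aryl-NH-indoles and related N–H azoles with vinylene carbonate to N-fused isoquinolines, which to my knowledge has not been shown on 2,2'-biindoles, with an indole C3–H as the C–H partner, or for this ring system.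

**Compound list**
1 | 6-bromoindolin-2-one (6-bromooxindole) | O=C1Cc2ccc(Br)cc2N1 | starting material
2 | N-[(2,6-dibromo-1H-indol-3-yl)methylidene]-N-methylmethanaminium bromide (not isolated) | C[N+](C)=Cc1c(Br)[nH]c2cc(Br)ccc12.[Br-] | intermediate
3 | 2,6-dibromo-1H-indole-3-carbaldehyde | O=Cc1c(Br)[nH]c2cc(Br)ccc12 | intermediate
4 | [1-(tert-butoxycarbonyl)-1H-indol-2-yl]boronic acid | CC(C)(C)OC(=O)n1c(B(O)O)cc2ccccc21 | starting material
5 | tert-butyl 6'-bromo-3'-formyl-1'H-[2,2'-biindole]-1-carboxylate | CC(C)(C)OC(=O)n1c(-c2[nH]c3cc(Br)ccc3c2C=O)cc2ccccc21 | intermediate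
6 | 6-bromo-1H,1'H-[2,2'-biindole]-3-carbaldehyde | O=Cc1c(-c2cc3ccccc3[nH]2)[nH]c2cc(Br)ccc12 | intermediate
7 | vinylene carbonate (1,3-dioxol-2-one) | O=C1OC=CO1 | starting material
8 | 6-bromo-3'-(2-oxoethyl)-1H,1'H-[2,2'-biindole]-3-carbaldehyde (not isolated) | O=CCc1c(-c2[nH]c3cc(Br)ccc3c2C=O)[nH]c2ccccc12 | intermediate
9 | 3-bromo-12H-pyrido[1,2-a:3,4-b']diindole-13-carbaldehyde (3-bromohomofascaplysin C, CNP0158590.0) | O=Cc1c2ccc(Br)cc2n2ccc3c4ccccc4[nH]c3c12 | target

**Total step count:** 4. **Longest linear sequence:** 4 (1 → 3 → 5 → 6 → 9).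

**Steps most likely to fail, with fallbacks**

Most at risk is step 4, the new annulation. The formyl-indole N–H is a weak nucleophile, the CHO group or N1'–H could steer rhodium to other C–H bonds, and aldehyde 8 could close by aldol condensation onto the formyl carbon (giving a formyl-indolo[2,3-a]carbazole) instead of onto N1. The fallback uses only known chemistry, sets out from 6 and comes back to the route at 9. The more acidic N1–H (vinylogous formamide, roughly five pKa units below the other indole N–H) is alkylated with bromoacetaldehyde diethyl acetal (K2CO3, cat. NaI, DMF, 90 °C) to give 6-bromo-1-(2,2-diethoxyethyl)-1H,1'H-[2,2'-biindole]-3-carbaldehyde F1. TsOH·H2O in toluene at 90 °C then brings about a Pomeranz–Fritsch-type Friedel–Crafts cyclisation of the oxocarbenium ion onto the nucleophilic C3' of the free indole, and loss of two ethanol gives 9.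

Second is step 2. The 2-indolylboronic acid 4 may protodeboronate faster than it couples with the hindered, N–H-acidic bromide 3, and some coupling at C6–Br is possible. The fallback sets out from 3 and comes back at 6, so it also makes step 3 unnecessary. Sonogashira coupling of the C2–Br with commercial 2-ethynylaniline (PdCl2(PPh3)2, CuI, Et3N, THF, 40 °C) gives 2-[(2-aminophenyl)ethynyl]-6-bromo-1H-indole-3-carbaldehyde F2. Castro-type 5-endo-dig hydroamination (CuI, DMF, 100 °C) then builds the second indole ring and gives 6.

Third is step 1. Bromo-Vilsmeier reactions with moisture-sensitive POBr3 can give modest yields or incomplete conversion of the lactam. The fallback sets out from 1 and comes back at 5; it installs the aldehyde after the biaryl bond instead of before. Deoxybromination of the lactam (POBr3, imidazole, ClCH2CH2Cl, 80 °C) gives 2,6-dibromo-1H-indole F3, which is used at once and coupled at its more reactive C2–Br with 4 under the conditions of step 2 to give tert-butyl 6'-bromo-1'H-[2,2'-biindole]-1-carboxylate F4. Vilsmeier–Haack formylation (POCl3, DMF, 0 °C to rt; aq. NaOAc) then takes place only at C3' of the free N–H indole, because the N-Boc indole is deactivated, and gives 5.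

**Further compounds**
F1 | step 4 | 6-bromo-1-(2,2-diethoxyethyl)-1H,1'H-[2,2'-biindole]-3-carbaldehyde | CCOC(Cn1c(-c2cc3ccccc3[nH]2)c(C=O)c2ccc(Br)cc21)OCC
F2 | step 2 | 2-[(2-aminophenyl)ethynyl]-6-bromo-1H-indole-3-carbaldehyde | Nc1ccccc1C#Cc1[nH]c2cc(Br)ccc2c1C=O
F3 | step 1 | 2,6-dibromo-1H-indole | Brc1cc2ccc(Br)cc2[nH]1
F4 | step 1 | tert-butyl 6'-bromo-1'H-[2,2'-biindole]-1-carboxylate | CC(C)(C)OC(=O)n1c(-c2cc3ccc(Br)cc3[nH]2)cc2ccccc21
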